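## Retrosynthetic overview

1. The target is debenzylated last; the interflavan C4(upper)–C8(lower) bond comes from a 4β-alkoxy 3-O-galloyl flavan electrophile and a benzylated flavan-3-ol nucleophile, and both partners are made from one flavan (21).
2. Flavan 21 has its phloroglucinol ring carried as a cyclohexenone: a 7-hydroxy-hexahydrochromen-5-one is aromatized by oxidation of the C7 carbinol, then benzylated.
3. The pyran ring F of the lower unit is cut at C4–C4a and O1–C8a, giving 5-hydroxycyclohexane-1,3-dione and a syn 2-alkoxy-3-silyloxy-3-arylpropanal. What allows this: ring D is a phloroglucinol, the enol of a cyclic 1,3-diketone, in which C4a lies between the oxygen-bearing C5 and C8a; C4a is therefore a dione carbon nucleophile and C8a a carbonyl carbon, and the symmetric dione poses no regiochemical question.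
4. The aldehyde gets both stereocenters (future C3 and C2) from an Evans syn glycolate aldol; because the C2–O bond is never broken, the syn pair maps directly onto the 2,3-cis (epi) series.
5. Ring order: ring E (bought aryl) → ring D as the dione → ring F by annulation → ring D aromatized → C4/C3 functionalization of the upper copy → interflavan bond.

Key step: step 7

Remark: flavan numbering is used for both units (upper unit: rings A, C, B; lower unit: phloroglucinol ring D, pyran ring F, pyrogallol ring E). Compounds 1, 3, 4, 7 and 23 are taken as purchased. Compound 16 forms as both C7 epimers, which converge in step 8.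

## Route

Step 1
Reactants: 1 phloroglucinol
Product: 2 5-hydroxycyclohexane-1,3-dione
Conditions: NaBH4, H2O, 0 °C → rt; then HCl to pH 2
Reagents that add atoms: none
Why: Borohydride reduces phloroglucinol through the keto tautomer of its anion, a carbonyl reduction that should stop at the dihydro stage because the product is a stabilized 1,3-diketone enolate; no stereocenter results in the symmetric dione.

Step 2
Reactants: 3 (S)-4-benzyloxazolidin-2-one; 4 2-(allyloxy)acetic acid
Product: 6 (S)-4-benzyl-3-[2-(allyloxy)acetyl]oxazolidin-2-one, via mixed pivalic anhydride 5 (not isolated)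
Conditions: pivaloyl chloride, Et3N, THF, −20 °C; then 3, LiCl, rt
Reagents that add atoms: none
Why: N-acylation of the oxazolidinone by the mixed pivalic anhydride occurs at the less hindered glycolyl carbonyl and is the standard entry to glycolyl imides; no stereocenter is formed.

Step 3
Reactants: 6 (S)-4-benzyl-3-[2-(allyloxy)acetyl]oxazolidin-2-one; 7 3,4,5-tris(benzyloxy)benzaldehyde
Product: 9 (S)-4-benzyl-3-{(2S,3R)-2-(allyloxy)-3-hydroxy-3-[3,4,5-tris(benzyloxy)phenyl]propanoyl}oxazolidin-2-one, via dibutylboron Z-enolate 8 (not isolated)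
Conditions: Bu2BOTf, iPr2NEt, CH2Cl2, −78 → 0 °C; 7, −78 → 0 °C; then pH 7 buffer, MeOH, 30% H2O2, 0 °C
Reagents that add atoms: none
Why: Evans syn aldol reaction: the boron Z-enolate reacts through a closed Zimmerman–Traxler chair in which the benzyl group of the auxiliary blocks one enolate face, so both new stereocenters (future C3 and C2 of the flavan) are set as the syn (2S,3R) pair that corresponds to the 2R,3R flavan.

Step 4
Reactants: 9 (S)-4-benzyl-3-{(2S,3R)-2-(allyloxy)-3-hydroxy-3-[3,4,5-tris(benzyloxy)phenyl]propanoyl}oxazolidin-2-one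
Product: 10 (2S,3R)-2-(allyloxy)-3-hydroxy-N-methoxy-N-methyl-3-[3,4,5-tris(benzyloxy)phenyl]propanamide
Conditions: MeNHOMe·HCl, AlMe3, THF, 0 °C → rt; aq. potassium sodium tartrate
Reagents that add atoms: N,O-dimethylhydroxylamine hydrochloride, CNOC.Cl
Why: Aluminium amide transamination (Weinreb amide formation) is directed to the exocyclic carbonyl by chelation of the free β-hydroxyl, should not epimerize the α-alkoxy centre and returns the auxiliary.

Step 5
Reactants: 10 (2S,3R)-2-(allyloxy)-3-hydroxy-N-methoxy-N-methyl-3-[3,4,5-tris(benzyloxy)phenyl]propanamide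
Product: 11 (2S,3R)-2-(allyloxy)-N-methoxy-N-methyl-3-(triethylsilyloxy)-3-[3,4,5-tris(benzyloxy)phenyl]propanamide
Conditions: Et3SiCl, imidazole, DMF, 0 °C → rt
Reagents that add atoms: chlorotriethylsilane, CC[Si](Cl)(CC)CC
Why: Standard silylation of the secondary benzylic alcohol; the triethylsilyl ether blocks retro-aldol and β-elimination in the next two steps and is labile enough to be removed by mild acid within step 7.

Step 6
Reactants: 11 (2S,3R)-2-(allyloxy)-N-methoxy-N-methyl-3-(triethylsilyloxy)-3-[3,4,5-tris(benzyloxy)phenyl]propanamide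
Product: 12 (2S,3R)-2-(allyloxy)-3-(triethylsilyloxy)-3-[3,4,5-tris(benzyloxy)phenyl]propanal
Conditions: iBu2AlH (DIBAL-H), THF, −78 °C; aq. potassium sodium tartrate
Reagents that add atoms: none
Why: Reduction of a Weinreb amide stops at the aldehyde because the chelated tetrahedral aluminium intermediate survives until work-up; the configurationally labile α-alkoxy aldehyde is used at once.

Step 7
Reactants: 2 5-hydroxycyclohexane-1,3-dione; 12 (2S,3R)-2-(allyloxy)-3-(triethylsilyloxy)-3-[3,4,5-tris(benzyloxy)phenyl]propanal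
Product: 16 (2R,3R)-3-(allyloxy)-7-hydroxy-2-[3,4,5-tris(benzyloxy)phenyl]-2,3,4,6,7,8-hexahydro-5H-chromen-5-one, via alkylidene dione 13 (not isolated), via silyl ether dione 14 (not isolated), via hydroxy dione 15 (not isolated)
Conditions: L-proline (10 mol%), Hantzsch ester (diethyl 2,6-dimethyl-1,4-dihydropyridine-3,5-dicarboxylate, 1.1 equiv), CH2Cl2/EtOH 4:1, rt; then PPTS (0.5 equiv), MeOH, 4 Å molecular sieves, rt → 40 °C
Reagents that add atoms: none
Why: Proline turns aldehyde 12 into an iminium ion that is attacked by the enol of dione 2 at its central carbon (future C4a), and Knoevenagel dehydration gives alkylidene dione 13, a doubly activated acceptor that takes a hydride from the Hantzsch ester at the exocyclic carbon (future C4) to give 14 with the C4–C4a bond in place. On acidification the triethylsilyl ether is methanolysed to 15, the freed C2 hydroxyl adds to the neighbouring enolized dione carbonyl (future C8a) to give a six-membered hemiketal, and loss of water gives the vinylogous ester 16 with the O1–C8a bond. The closest known reaction types are the organocatalytic three-component reductive alkylation of cyclic 1,3-diones with aldehydes and Hantzsch ester, and the acid-catalysed conversion of 1,3-diones and alcohols (here a tethered 3-hydroxyalkyl chain) into 3-alkoxy-enones. Ring F closes by 6-exo-trig addition of oxygen to the carbonyl followed by dehydration, a net addition–elimination at a vinylogous acid. No lasting stereocenter is created: C3 and C2 come unchanged from step 3 because the C2–O bond is never broken, so the syn aldol pair becomes the 2,3-cis flavan, and the C7 carbinol forms as both epimers that are erased in step 8. The step needs C- over O-alkylation (secured by the Knoevenagel–reduction path), six- over five-membered closure (secured by the allyl ether on O3), no regiochemical choice (the two dione carbonyls are equivalent) and retention of the C7 oxygen and of the α-alkoxy centre (helped by fast hydride transfer and the weakly acidic medium).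

Step 8
Reactants: 16 (2R,3R)-3-(allyloxy)-7-hydroxy-2-[3,4,5-tris(benzyloxy)phenyl]-2,3,4,6,7,8-hexahydro-5H-chromen-5-one
Product: 18 3-O-allyl-3',4',5'-tri-O-benzyl-(−)-epigallocatechin, via bicyclic diketone 17 (not isolated)
Conditions: (COCl)2, DMSO, CH2Cl2, −78 °C; Et3N, −78 → 0 °C
Reagents that add atoms: none
Why: Swern oxidation of the secondary C7 carbinol gives a cyclic 1,3-diketone that is the keto tautomer of a phloroglucinol mono-ether and should enolize irreversibly to aromatic ring D, so no separate dehydrogenation is needed and the C7 stereocenter disappears.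

Step 9
Reactants: 18 3-O-allyl-3',4',5'-tri-O-benzyl-(−)-epigallocatechin
Product: 19 3-O-allyl-5,7,3',4',5'-penta-O-benzyl-(−)-epigallocatechin
Conditions: BnBr, K2CO3, DMF, rt
Reagents that add atoms: benzyl bromide, BrCc1ccccc1
Why: Williamson O-benzylation of the two phenols under mild carbonate conditions is routine for flavan-3-ols and leaves the allyl ether and both stereocenters untouched.

Step 10
Reactants: 19 3-O-allyl-5,7,3',4',5'-penta-O-benzyl-(−)-epigallocatechin
Product: 21 5,7,3',4',5'-penta-O-benzyl-(−)-epigallocatechin, via propenyl ether 20 (not isolated)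
Conditions: [Ir(cod)(PMePh2)2]PF6 (3 mol%, H2-activated), THF, rt; then 0.5 M HCl, THF/H2O, rt
Reagents that add atoms: none
Why: Iridium hydride catalysed isomerization of the allyl ether to the enol ether followed by mild acid hydrolysis frees the 3-hydroxyl without touching benzyl ethers or stereocenters.

Step 11
Reactants: 21 5,7,3',4',5'-penta-O-benzyl-(−)-epigallocatechin
Product: 22 (2R,3R,4S)-4-(2-ethoxyethoxy)-5,7,3',4',5'-penta-O-benzyl-epigallocatechin
Conditions: DDQ, 2-ethoxyethanol, CH2Cl2, rt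
Reagents that add atoms: 2-ethoxyethanol, CCOCCO
Why: DDQ benzylic oxidation: hydride abstraction at C4, activated by the 5,7-dioxygenated ring A, gives a quinone methide-type cation that the alcohol traps from the face anti to the C2 aryl and C3 hydroxyl groups (4β ether, a temporary stereocenter that is ionized again in step 13).

Step 12
Reactants: 22 (2R,3R,4S)-4-(2-ethoxyethoxy)-5,7,3',4',5'-penta-O-benzyl-epigallocatechin; 23 3,4,5-tris(benzyloxy)benzoic acid
Product: 24 (2R,3R,4S)-4-(2-ethoxyethoxy)-5,7,3',4',5'-penta-O-benzyl-epigallocatechin 3-O-[3,4,5-tris(benzyloxy)benzoate]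
Conditions: DCC, DMAP, CH2Cl2, rt
Reagents that add atoms: none
Why: Steglich esterification is the usual way to galloylate the hindered axial 3-hydroxyl of benzylated flavan-3-ols and does not disturb the C4 ether.

Step 13
Reactants: 24 (2R,3R,4S)-4-(2-ethoxyethoxy)-5,7,3',4',5'-penta-O-benzyl-epigallocatechin 3-O-[3,4,5-tris(benzyloxy)benzoate]; 21 5,7,3',4',5'-penta-O-benzyl-(−)-epigallocatechin
Product: 25 trideca-O-benzyl epigallocatechin-3-O-gallate-(4β→8)-epigallocatechin
Conditions: 21 (3 equiv), TMSOTf (0.5 equiv), CH2Cl2, −78 → −40 °C; aq. NaHCO3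
Reagents that add atoms: none
Why: Lewis acid mediated flavan C4–C8 Friedel–Crafts coupling: TMSOTf ionizes the C4 ether, the C3 gallate (neighbouring group participation on the α face) and the C2 aryl group steer the nucleophile to the β face so that the new upper C4 stereocenter is 3,4-trans (4β), and attack comes from C8 of 21, its most nucleophilic ring-D position, with the recoverable excess of 21 suppressing oligomerization.

Step 14
Reactants: 25 trideca-O-benzyl epigallocatechin-3-O-gallate-(4β→8)-epigallocatechin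
Product: 26 epigallocatechin-3-O-gallate-(4β→8)-epigallocatechin (CNP0194932.2)
Conditions: H2 (1 atm), Pd(OH)2/C, THF/MeOH/H2O, rt; filtration under argon, lyophilization
Reagents that add atoms: none
Why: Hydrogenolysis of the thirteen benzyl ethers over Pd(OH)2/C under neutral conditions should leave the gallate ester, the interflavan bond and all five stereocenters untouched.

## Compound list

1 | phloroglucinol | Oc1cc(O)cc(O)c1 | starting material
2 | 5-hydroxycyclohexane-1,3-dione | O=C1CC(O)CC(=O)C1 | intermediate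
3 | (S)-4-benzyloxazolidin-2-one | O=C1N[C@@H](Cc2ccccc2)CO1 | starting material
4 | 2-(allyloxy)acetic acid | C=CCOCC(=O)O | starting material
5 | 2-(allyloxy)acetic pivalic anhydride (not isolated) | C=CCOCC(=O)OC(=O)C(C)(C)C | intermediate
6 | (S)-4-benzyl-3-[2-(allyloxy)acetyl]oxazolidin-2-one | C=CCOCC(=O)N1[C@@H](Cc2ccccc2)COC1=O | intermediate
7 | 3,4,5-tris(benzyloxy)benzaldehyde | O=Cc1cc(OCc2ccccc2)c(OCc2ccccc2)c(OCc2ccccc2)c1 | starting material
8 | dibutylboron Z-enolate of 6 (not isolated) | C=CCO/C=C(\OB(CCCC)CCCC)N1[C@@H](Cc2ccccc2)COC1=O | intermediate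
9 | (S)-4-benzyl-3-{(2S,3R)-2-(allyloxy)-3-hydroxy-3-[3,4,5-tris(benzyloxy)phenyl]propanoyl}oxazolidin-2-one | C=CCO[C@H](C(=O)N1[C@@H](Cc2ccccc2)COC1=O)[C@H](O)c1cc(OCc2ccccc2)c(OCc2ccccc2)c(OCc2ccccc2)c1 | intermediate
10 | (2S,3R)-2-(allyloxy)-3-hydroxy-N-methoxy-N-methyl-3-[3,4,5-tris(benzyloxy)phenyl]propanamide | C=CCO[C@H](C(=O)N(C)OC)[C@H](O)c1cc(OCc2ccccc2)c(OCc2ccccc2)c(OCc2ccccc2)c1 | intermediate
11 | (2S,3R)-2-(allyloxy)-N-methoxy-N-methyl-3-(triethylsilyloxy)-3-[3,4,5-tris(benzyloxy)phenyl]propanamide | C=CCO[C@H](C(=O)N(C)OC)[C@H](O[Si](CC)(CC)CC)c1cc(OCc2ccccc2)c(OCc2ccccc2)c(OCc2ccccc2)c1 | intermediate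
12 | (2S,3R)-2-(allyloxy)-3-(triethylsilyloxy)-3-[3,4,5-tris(benzyloxy)phenyl]propanal | C=CCO[C@H](C=O)[C@H](O[Si](CC)(CC)CC)c1cc(OCc2ccccc2)c(OCc2ccccc2)c(OCc2ccccc2)c1 | intermediate
13 | 2-{(2R,3R)-2-(allyloxy)-3-(triethylsilyloxy)-3-[3,4,5-tris(benzyloxy)phenyl]propylidene}-5-hydroxycyclohexane-1,3-dione (not isolated) | C=CCO[C@H](C=C1C(=O)CC(O)CC1=O)[C@H](O[Si](CC)(CC)CC)c1cc(OCc2ccccc2)c(OCc2ccccc2)c(OCc2ccccc2)c1 | intermediate
14 | 2-{(2R,3R)-2-(allyloxy)-3-(triethylsilyloxy)-3-[3,4,5-tris(benzyloxy)phenyl]propyl}-5-hydroxycyclohexane-1,3-dione (not isolated) | C=CCO[C@H](CC1C(=O)CC(O)CC1=O)[C@H](O[Si](CC)(CC)CC)c1cc(OCc2ccccc2)c(OCc2ccccc2)c(OCc2ccccc2)c1 | intermediate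
15 | 2-{(2R,3R)-2-(allyloxy)-3-hydroxy-3-[3,4,5-tris(benzyloxy)phenyl]propyl}-5-hydroxycyclohexane-1,3-dione (not isolated) | C=CCO[C@H](CC1C(=O)CC(O)CC1=O)[C@H](O)c1cc(OCc2ccccc2)c(OCc2ccccc2)c(OCc2ccccc2)c1 | intermediate
16 | (2R,3R)-3-(allyloxy)-7-hydroxy-2-[3,4,5-tris(benzyloxy)phenyl]-2,3,4,6,7,8-hexahydro-5H-chromen-5-one (both C7 epimers) | C=CCO[C@@H]1CC2=C(CC(O)CC2=O)O[C@@H]1c1cc(OCc2ccccc2)c(OCc2ccccc2)c(OCc2ccccc2)c1 | intermediate
17 | (2R,3R)-3-(allyloxy)-2-[3,4,5-tris(benzyloxy)phenyl]-2,3,4,8-tetrahydro-5H-chromene-5,7(6H)-dione (not isolated) | C=CCO[C@@H]1CC2=C(CC(=O)CC2=O)O[C@@H]1c1cc(OCc2ccccc2)c(OCc2ccccc2)c(OCc2ccccc2)c1 | intermediate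
18 | 3-O-allyl-3',4',5'-tri-O-benzyl-(−)-epigallocatechin | C=CCO[C@@H]1Cc2c(O)cc(O)cc2O[C@@H]1c1cc(OCc2ccccc2)c(OCc2ccccc2)c(OCc2ccccc2)c1 | intermediate
19 | 3-O-allyl-5,7,3',4',5'-penta-O-benzyl-(−)-epigallocatechin | C=CCO[C@@H]1Cc2c(OCc3ccccc3)cc(OCc3ccccc3)cc2O[C@@H]1c1cc(OCc2ccccc2)c(OCc2ccccc2)c(OCc2ccccc2)c1 | intermediate
20 | 3-O-[(E)-prop-1-enyl]-5,7,3',4',5'-penta-O-benzyl-(−)-epigallocatechin (not isolated) | C/C=C/O[C@@H]1Cc2c(OCc3ccccc3)cc(OCc3ccccc3)cc2O[C@@H]1c1cc(OCc2ccccc2)c(OCc2ccccc2)c(OCc2ccccc2)c1 | intermediate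
21 | 5,7,3',4',5'-penta-O-benzyl-(−)-epigallocatechin | O[C@@H]1Cc2c(OCc3ccccc3)cc(OCc3ccccc3)cc2O[C@@H]1c1cc(OCc2ccccc2)c(OCc2ccccc2)c(OCc2ccccc2)c1 | intermediate
22 | (2R,3R,4S)-4-(2-ethoxyethoxy)-5,7,3',4',5'-penta-O-benzyl-epigallocatechin | O[C@@H]1[C@@H](OCCOCC)c2c(OCc3ccccc3)cc(OCc3ccccc3)cc2O[C@@H]1c1cc(OCc2ccccc2)c(OCc2ccccc2)c(OCc2ccccc2)c1 | intermediate
23 | 3,4,5-tris(benzyloxy)benzoic acid | OC(=O)c1cc(OCc2ccccc2)c(OCc2ccccc2)c(OCc2ccccc2)c1 | starting material
24 | (2R,3R,4S)-4-(2-ethoxyethoxy)-5,7,3',4',5'-penta-O-benzyl-epigallocatechin 3-O-[3,4,5-tris(benzyloxy)benzoate] | O=C(O[C@@H]1[C@@H](OCCOCC)c2c(OCc3ccccc3)cc(OCc3ccccc3)cc2O[C@@H]1c1cc(OCc2ccccc2)c(OCc2ccccc2)c(OCc2ccccc2)c1)c1cc(OCc2ccccc2)c(OCc2ccccc2)c(OCc2ccccc2)c1 | intermediate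
25 | trideca-O-benzyl epigallocatechin-3-O-gallate-(4β→8)-epigallocatechin | O=C(O[C@@H]1[C@@H](c2c(OCc3ccccc3)cc(OCc3ccccc3)c3c2O[C@H](c2cc(OCc4ccccc4)c(OCc4ccccc4)c(OCc4ccccc4)c2)[C@H](O)C3)c2c(OCc3ccccc3)cc(OCc3ccccc3)cc2O[C@@H]1c1cc(OCc2ccccc2)c(OCc2ccccc2)c(OCc2ccccc2)c1)c1cc(OCc2ccccc2)c(OCc2ccccc2)c(OCc2ccccc2)c1 | intermediate
26 | epigallocatechin-3-O-gallate-(4β→8)-epigallocatechin (CNP0194932.2) | O=C(O[C@@H]1[C@@H](c2c(O)cc(O)c3c2O[C@H](c2cc(O)c(O)c(O)c2)[C@H](O)C3)c2c(O)cc(O)cc2O[C@@H]1c1cc(O)c(O)c(O)c1)c1cc(O)c(O)c(O)c1 | target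

## Step count and risks

Total steps: 14. Longest linear sequence: 13 steps (steps 2 to 14; step 1 is a one-step side branch).

Steps most likely to fail:

1. Step 7. The C7 oxygen may be lost by β-elimination and aromatization to a 7-deoxy phenol during the acid stage, the α-alkoxy aldehyde may epimerize through its enamine, or a second dione may add to the alkylidene dione before hydride transfer. Fallback: ring D would be brought in already aromatic and the same two bonds made in separate, known operations. Purchased 1,3-bis(benzyloxy)-5-fluorobenzene would be brominated (NBS, MeCN, 0 °C) ortho to fluorine to give 1,5-bis(benzyloxy)-2-bromo-3-fluorobenzene F1. Bromine–lithium exchange (n-BuLi, THF, −78 °C) would give [2,4-bis(benzyloxy)-6-fluorophenyl]lithium F2, which adds to aldehyde 12 to give the benzylic carbinol F3 (C4–C4a bond, both C4 epimers). Ionic deoxygenation of this doubly alkoxy-activated benzylic alcohol (Et3SiH, CF3CO2H, CH2Cl2, −40 °C), which also cleaves the silyl ether, would give the fluoro alcohol F4. Intramolecular nucleophilic aromatic substitution of the fluoride, which sits meta to both benzyloxy groups, by the C2 alkoxide (KN(SiMe3)2, THF, 60 °C) would close the O1–C8a bond with retention at C2. The fallback sets out from 12 and comes back at 19, so steps 8 and 9 are then not needed.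

2. Step 8. The activated C7 oxygen may undergo β-elimination instead of oxidation, or the nascent electron-rich phloroglucinol may be over-oxidized or thiomethylated by excess activated DMSO. Fallback: aromatization by dehydrogenation with the C7 oxygen protected first. Compound 16 would be O-benzylated under acid (benzyl 2,2,2-trichloroacetimidate, TfOH cat., CH2Cl2) to the 7-benzyloxy ketone F5. Kinetic enolization with in situ silylation (LiN(iPr)2, Me3SiCl, THF, −78 °C) would give the trimethylsilyl dienol ether F6. Saegusa–Ito dehydrogenation (Pd(OAc)2, MeCN, rt) would give a cross-conjugated dienone that tautomerizes to the 7-benzyloxy-5-hydroxy flavan F7. Benzylation of the single phenol (BnBr, K2CO3, DMF) then gives 19. The fallback sets out from 16 and comes back at 19.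

3. Step 13. Ionization of the galloylated electrophile may be sluggish, and ester migration, attack through C6 or chain extension to oligomers may compete. Fallback: the order of coupling and acylation would be changed. Ether 22, with its free 3-hydroxyl, would be coupled (TMSOTf, CH2Cl2, −78 °C) with an excess of the 3-O-allyl flavan 19 to give the 4β→8 dimer with a free upper 3-hydroxyl and a lower 3-O-allyl group F8. Steglich esterification with acid 23 (DCC, DMAP) would give the upper 3-O-gallate F9. Isomerization of the allyl ether ([Ir(cod)(PMePh2)2]PF6, H2-activated, THF) would give the propenyl ether F10, and hydrolysis (0.5 M HCl, THF) would give 25. The fallback sets out from 22 and 19 and comes back at 25.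

## Further compounds

F1 | step 7 | 1,5-bis(benzyloxy)-2-bromo-3-fluorobenzene | Fc1cc(OCc2ccccc2)cc(OCc2ccccc2)c1Br
F2 | step 7 | [2,4-bis(benzyloxy)-6-fluorophenyl]lithium | [Li]c1c(F)cc(OCc2ccccc2)cc1OCc1ccccc1
F3 | step 7 | (2R,3R)-2-(allyloxy)-1-[2,4-bis(benzyloxy)-6-fluorophenyl]-3-(triethylsilyloxy)-3-[3,4,5-tris(benzyloxy)phenyl]propan-1-ol (both C1 epimers) | C=CCO[C@H](C(O)c1c(F)cc(OCc2ccccc2)cc1OCc1ccccc1)[C@H](O[Si](CC)(CC)CC)c1cc(OCc2ccccc2)c(OCc2ccccc2)c(OCc2ccccc2)c1
F4 | step 7 | (1R,2R)-2-(allyloxy)-3-[2,4-bis(benzyloxy)-6-fluorophenyl]-1-[3,4,5-tris(benzyloxy)phenyl]propan-1-ol | C=CCO[C@H](Cc1c(F)cc(OCc2ccccc2)cc1OCc1ccccc1)[C@H](O)c1cc(OCc2ccccc2)c(OCc2ccccc2)c(OCc2ccccc2)c1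
F5 | step 8 | (2R,3R)-3-(allyloxy)-7-(benzyloxy)-2-[3,4,5-tris(benzyloxy)phenyl]-2,3,4,6,7,8-hexahydro-5H-chromen-5-one | C=CCO[C@@H]1CC2=C(CC(OCc3ccccc3)CC2=O)O[C@@H]1c1cc(OCc2ccccc2)c(OCc2ccccc2)c(OCc2ccccc2)c1
F6 | step 8 | trimethylsilyl dienol ether of F5 | C=CCO[C@@H]1CC2=C(CC(OCc3ccccc3)C=C2O[Si](C)(C)C)O[C@@H]1c1cc(OCc2ccccc2)c(OCc2ccccc2)c(OCc2ccccc2)c1
F7 | step 8 | 3-O-allyl-7,3',4',5'-tetra-O-benzyl-(−)-epigallocatechin | C=CCO[C@@H]1Cc2c(O)cc(OCc3ccccc3)cc2O[C@@H]1c1cc(OCc2ccccc2)c(OCc2ccccc2)c(OCc2ccccc2)c1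
F8 | step 13 | deca-O-benzyl epigallocatechin-(4β→8)-(3-O-allyl)epigallocatechin | O[C@@H]1[C@@H](c2c(OCc3ccccc3)cc(OCc3ccccc3)c3c2O[C@H](c2cc(OCc4ccccc4)c(OCc4ccccc4)c(OCc4ccccc4)c2)[C@H](OCC=C)C3)c2c(OCc3ccccc3)cc(OCc3ccccc3)cc2O[C@@H]1c1cc(OCc2ccccc2)c(OCc2ccccc2)c(OCc2ccccc2)c1
F9 | step 13 | trideca-O-benzyl epigallocatechin-3-O-gallate-(4β→8)-(3-O-allyl)epigallocatechin | O=C(O[C@@H]1[C@@H](c2c(OCc3ccccc3)cc(OCc3ccccc3)c3c2O[C@H](c2cc(OCc4ccccc4)c(OCc4ccccc4)c(OCc4ccccc4)c2)[C@H](OCC=C)C3)c2c(OCc3ccccc3)cc(OCc3ccccc3)cc2O[C@@H]1c1cc(OCc2ccccc2)c(OCc2ccccc2)c(OCc2ccccc2)c1)c1cc(OCc2ccccc2)c(OCc2ccccc2)c(OCc2ccccc2)c1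
F10 | step 13 | trideca-O-benzyl epigallocatechin-3-O-gallate-(4β→8)-[3-O-(E)-prop-1-enyl]epigallocatechin | O=C(O[C@@H]1[C@@H](c2c(OCc3ccccc3)cc(OCc3ccccc3)c3c2O[C@H](c2cc(OCc4ccccc4)c(OCc4ccccc4)c(OCc4ccccc4)c2)[C@H](O/C=C/C)C3)c2c(OCc3ccccc3)cc(OCc3ccccc3)cc2O[C@@H]1c1cc(OCc2ccccc2)c(OCc2ccccc2)c(OCc2ccccc2)c1)c1cc(OCc2ccccc2)c(OCc2ccccc2)c(OCc2ccccc2)c1
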